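L's slowness was where I started, because G at its charge captures J with a half-life of 0.289 min, and L's own half-life of 7.2 min stands far above that.

    D → X (k1 = 0.0058 s⁻¹)
    G + J → G.J (k2 = 0.25 L mol⁻¹ s⁻¹)
    G + D ⇌ G.D (K3 = 27 L mol⁻¹, k3 = 0.094 L mol⁻¹ s⁻¹)
    L → J (k4 = 0.0016 s⁻¹)
    J → D (k5 = 2.3 × 10⁻⁴ s⁻¹)

| setting | Monday's | Sunday's | Thursday's | Friday's |
|---|---|---|---|---|
| L | 0.20 M | 0.20 M | 0.20 M (fed, over 4.00 min) | 0.20 M |
| G | 0.160 M | 0.160 M | 0.160 M | 0.160 M |
| remark | a single well-mixed tank run continuously and read at steady state, 40.0 min in it on average | a single well-mixed tank run continuously and read at steady state, 8.0 min in it on average | a stirred flask in which L is dosed at a steady rate over 4.00 min without added volume, worked up at 8.0 min | everything together in a closed stirred flask, run for 8.0 min |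
| time |  |  | 8.0 min | 8.0 min |

- the set-up with the highest amount of G.J at the outlet or at the end, in percent of the L put in ("none" if the first two lie within 2 percentage points) (Monday's / Sunday's / Thursday's / Friday's / none)
- amount of G.J at the outlet or at the end, in percent of the L put in, Monday's
- amount of G.J at the outlet or at the end, in percent of the L put in, Sunday's
- amount of G.J at the outlet or at the end, in percent of the L put in, Thursday's
- amount of G.J at the outlet or at the end, in percent of the L put in, Friday's

G was the limiting reagent, its charge being 80.0% of L's, so I kept the books on G.

1. I reckoned the L left from the first-order step and each vessel's clock: 46.4% in Friday's flask, 56.6% in Thursday's, 56.6% in Sunday's tank and 20.7% in Monday's.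

2. I took free J as steady (a quasi-steady state), made by L as fast as G takes it, so the J standing per L left is the hold-up ratio 4.00%, which is the L rate constant over the capture rate constant times G, given here at G's full charge and divided by the fraction of G still free as G falls.

3. I left D and G.D out of the books, because J passes to D at 2.3 × 10⁻⁴ s⁻¹, far below the capture rate of 0.0400 s⁻¹ at G's charge; I booked no outlet loss of J in the tanks either.

4. Solving Friday's ledger against itself left 38.9% of G free and 61.1% as G.J, which closes the books on G and makes 48.8% of the L charged.

5. The same ledger gave 39.0% for Thursday's, 39.0% for Sunday's and 71.5% for Monday's, so I put Monday's first.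

The forecast gave 70.1%, 39%, 38.8% and 48.7% for Monday's, Sunday's, Thursday's and Friday's, naming Monday's as best, on the ground that “J is trapped by G almost as soon as it forms”, and on Monday's it stood 1.4 percentage points below my figure.

The simulation gave 70.1%, 39.0%, 38.9% and 48.6% in that order, with Monday's as best.

In Thursday's flask at 4.62 min, J's half-life by capture read 0.37 min against 7.2 min for L, a ratio of 5.14%, which is the hold-up ratio at the G then free. At 8.00 min Thursday's flask held J at 4.27% beside L at 56.6%, a reading of 7.54%, while the hold-up ratio over the 51.3% of G still free gives 7.80%.

For Thursday's flask read at 5.0 min, the ledger gives L at 75.4%, G free at 74.4%, J at 4.05% and G.J at 20.5%. The simulation of that flask gave 75.4%, 74%, 3.92% and 20.5%.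

(Its constants are assumed; the result is computed.)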